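The route rests on cutting the side chain (numbered from CO2H = C1 to C9 on the chroman) between olefinic C7 and methylene C8. C8 is two carbons out from the quaternary C2 of the pyran ring, i.e. the terminal carbon of a C2-vinyl group. Anti-Markovnikov hydroboration of (S)-2-vinylchroman 7, followed in the same flask by B-alkyl Suzuki–Miyaura coupling with dienyl iodide 13, therefore joins the two halves and carries the (6E) and (2Z) geometries over unchanged. The precursor pair is a vinylchroman whose stereocentre comes from an enantioselective Wacker-type cyclization, and an iodide made by carboalumination–iodination and Still–Gennari olefination.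

Key step: step 8

Assumption: the sense of induction of Pd(OCOCF3)2/(S,S)-Bn-BOXAX in step 4 is assigned by analogy with related alkenylphenol cyclizations; if the (R)-chroman forms, (R,R)-Bn-BOXAX is used with nothing else changed.

Step 1
Reactants: 1 2,4-dihydroxy-6-methylbenzaldehyde
Product: 2 2-hydroxy-6-methyl-4-[(triisopropylsilyl)oxy]benzaldehyde
Conditions: iPr3SiCl (1.05 equiv), imidazole (2 equiv), CH2Cl2, 0 °C → rt
Reagents that add atoms: chlorotriisopropylsilane, CC(C)[Si](Cl)(C(C)C)C(C)C
Why: The 2-hydroxyl is held in an intramolecular hydrogen bond to the formyl group and is flanked by it, so silylation with the bulky chloride should occur selectively at the free 4-hydroxyl.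

Step 2
Reactants: 2 2-hydroxy-6-methyl-4-[(triisopropylsilyl)oxy]benzaldehyde
Product: 3 3-methyl-5-[(triisopropylsilyl)oxy]-2-vinylphenol
Conditions: Ph3PCH3Br (2.5 equiv), KOtBu (2.5 equiv), THF, 0 °C → rt
Reagents that add atoms: methyltriphenylphosphonium bromide, C[P+](c1ccccc1)(c1ccccc1)c1ccccc1.[Br-]
Why: Wittig methylenation, in which the phenol is only deprotonated by the first equivalent of ylide and the hindered aryl silyl ether is inert, so only the formyl group is converted.

Step 3
Reactants: 3 3-methyl-5-[(triisopropylsilyl)oxy]-2-vinylphenol; 4 (Z)-2-bromobut-2-ene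
Product: 6 3-methyl-2-[(3Z)-3-methylpent-3-en-1-yl]-5-[(triisopropylsilyl)oxy]phenol, via bis(9-BBN) adduct 5 (not isolated)
Conditions: 9-BBN (2.3 equiv), THF, 0 °C → rt; then 4 (1.5 equiv), PdCl2(dppf)·CH2Cl2 (5 mol %), 3 M aq K3PO4, DMF, 50 °C
Reagents that add atoms: none
Why: 9-BBN first caps the phenol and then hydroborates the hindered styrene at its terminal carbon, and the B-alkyl Suzuki–Miyaura coupling with the alkenyl bromide proceeds with retention, so the (Z) geometry of 4 should be carried into 6 while the aqueous base frees the phenol again.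

Step 4
Reactants: 6 3-methyl-2-[(3Z)-3-methylpent-3-en-1-yl]-5-[(triisopropylsilyl)oxy]phenol
Product: 7 (2S)-2,5-dimethyl-7-[(triisopropylsilyl)oxy]-2-vinylchroman
Conditions: Pd(OCOCF3)2 (10 mol %), (S,S)-Bn-BOXAX [2,2′-bis((4S)-4-benzyl-4,5-dihydrooxazol-2-yl)-1,1′-binaphthyl] (20 mol %), p-benzoquinone (4 equiv), MeOH, rt
Reagents that add atoms: none
Why: Enantioselective Wacker-type oxidative cyclization, in which the divalent palladium–bis(oxazoline) complex binds one face of the trisubstituted alkene, the phenol oxygen attacks the methyl-bearing carbon in a 6-exo-trig oxypalladation that sets C2 as (S) under ligand control, and β-hydride elimination toward the only β-hydrogens available (the terminal CH3) unveils the vinyl group while p-benzoquinone returns zerovalent palladium to the divalent state.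

Step 5
Reactants: 8 pent-4-yn-1-ol
Product: 10 (4E)-5-iodo-4-methylpent-4-en-1-ol, via alkenylalane 9 (not isolated)
Conditions: Me3Al (3 equiv), Cp2ZrCl2 (0.25 equiv), CH2Cl2, 0 °C → rt; then I2 (1.2 equiv), THF, −30 → 0 °C; aq K2CO3 work-up
Reagents that add atoms: trimethylaluminium, C[Al](C)C; iodine, II
Why: Zr-catalysed carboalumination (Negishi) adds methyl and aluminium syn across the terminal alkyne with methyl on the internal carbon, and iododealumination with retention should fix the (E)-trisubstituted iodoalkene.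

Step 6
Reactants: 10 (4E)-5-iodo-4-methylpent-4-en-1-ol
Product: 11 (4E)-5-iodo-4-methylpent-4-enal
Conditions: Dess–Martin periodinane (1.2 equiv), CH2Cl2, 0 °C → rt
Reagents that add atoms: none
Why: Dess–Martin oxidation stops at the aldehyde under near-neutral conditions that leave the alkenyl iodide untouched.

Step 7
Reactants: 11 (4E)-5-iodo-4-methylpent-4-enal; 12 ethyl 2-[bis(2,2,2-trifluoroethoxy)phosphoryl]propanoate
Product: 13 ethyl (2Z,6E)-7-iodo-2,6-dimethylhepta-2,6-dienoate
Conditions: 12 (1.2 equiv), KN(SiMe3)2 (1.15 equiv), 18-crown-6 (3 equiv), THF, −78 °C; then 11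
Reagents that add atoms: none
Why: Still–Gennari variant of the Horner–Wadsworth–Emmons reaction, in which the electron-poor bis(trifluoroethyl) phosphonate with a dissociated potassium counter-ion eliminates rapidly from the kinetic adduct and should give the (Z)-2-methyl enoate, while the alkenyl iodide has no hydrogen on the neighbouring sp2 carbon and cannot eliminate.

Step 8
Reactants: 7 (2S)-2,5-dimethyl-7-[(triisopropylsilyl)oxy]-2-vinylchroman; 13 ethyl (2Z,6E)-7-iodo-2,6-dimethylhepta-2,6-dienoate
Product: 15 ethyl (2Z,6E)-9-{(2R)-2,5-dimethyl-7-[(triisopropylsilyl)oxy]chroman-2-yl}-2,6-dimethylnona-2,6-dienoate, via B-alkyl-9-BBN 14 (not isolated)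
Conditions: 7 (1.2 equiv), 9-BBN (1.5 equiv), THF, 0 °C → rt; H2O; then 13 (1.0 equiv), PdCl2(dppf)·CH2Cl2 (10 mol %), AsPh3 (10 mol %), 3 M aq K3PO4 (3 equiv), DMF, rt
Reagents that add atoms: none
Why: 9-BBN adds to the C2-vinyl group of the pyran ring with boron on the terminal carbon, because the neighbouring quaternary C2 and the bulk of the reagent exclude the internal position, and the resulting primary alkylborane 14 carries boron γ to O1 so that no β-alkoxy elimination can occur. Zerovalent palladium then inserts into the C–I bond of 13 with retention, the base-activated borate transfers its primary alkyl group to divalent palladium in preference to the secondary bicyclic carbons, and reductive elimination forges the C8–C7 bond. The closest known reaction type is the B-alkyl Suzuki–Miyaura coupling of a hydroborated terminal alkene with an (E)-alkenyl iodide. No ring is closed and no stereocentre is formed; the C2 stereocentre lies two bonds from the reacting carbon and is not touched. The step needs chemoselectivity for the vinyl group over the alkenes of 13, secured by completing the hydroboration and destroying excess B–H with water before 13 is added, and it needs retention of the (6E) and (2Z) geometries, secured by the stereoretentive oxidative addition and by the mild phosphate base at room temperature, which should also spare the ethyl ester and the aryl silyl ether.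

Step 9
Reactants: 15 ethyl (2Z,6E)-9-{(2R)-2,5-dimethyl-7-[(triisopropylsilyl)oxy]chroman-2-yl}-2,6-dimethylnona-2,6-dienoate
Product: 16 (2Z,6E)-9-[(2R)-7-hydroxy-2,5-dimethylchroman-2-yl]-2,6-dimethylnona-2,6-dienoic acid (CNP0244790.1)
Conditions: LiOH·H2O (10 equiv), 1,4-dioxane/H2O (2:1), 50 °C; then 1 M HCl to pH 3, 0 °C
Reagents that add atoms: lithium hydroxide, [Li+].[OH-]
Why: Excess hydroxide saponifies the ethyl ester and attacks silicon of the aryl silyl ether (phenoxide as leaving group) in the same flask, the carboxylate formed resists conjugate addition so the (2Z) geometry should be retained, and C2 is not involved.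

Compound list
1 | 2,4-dihydroxy-6-methylbenzaldehyde | Cc1cc(O)cc(O)c1C=O | starting material
2 | 2-hydroxy-6-methyl-4-[(triisopropylsilyl)oxy]benzaldehyde | Cc1cc(O[Si](C(C)C)(C(C)C)C(C)C)cc(O)c1C=O | intermediate
3 | 3-methyl-5-[(triisopropylsilyl)oxy]-2-vinylphenol | C=Cc1c(C)cc(O[Si](C(C)C)(C(C)C)C(C)C)cc1O | intermediate
4 | (Z)-2-bromobut-2-ene | C/C=C(/C)Br | starting material
5 | 9-{2-[2-(9-borabicyclo[3.3.1]nonan-9-yloxy)-6-methyl-4-[(triisopropylsilyl)oxy]phenyl]ethyl}-9-borabicyclo[3.3.1]nonane | Cc1cc(O[Si](C(C)C)(C(C)C)C(C)C)cc(OB2C3CCCC2CCC3)c1CCB1C2CCCC1CCC2 | intermediate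
6 | 3-methyl-2-[(3Z)-3-methylpent-3-en-1-yl]-5-[(triisopropylsilyl)oxy]phenol | C/C=C(/C)CCc1c(C)cc(O[Si](C(C)C)(C(C)C)C(C)C)cc1O | intermediate
7 | (2S)-2,5-dimethyl-7-[(triisopropylsilyl)oxy]-2-vinylchroman | C=C[C@]1(C)CCc2c(C)cc(O[Si](C(C)C)(C(C)C)C(C)C)cc2O1 | intermediate
8 | pent-4-yn-1-ol | C#CCCCO | starting material
9 | dimethyl[(1E)-5-(dimethylalumanyloxy)-2-methylpent-1-en-1-yl]alumane | C[Al](C)OCCC/C(C)=C/[Al](C)C | intermediate
10 | (4E)-5-iodo-4-methylpent-4-en-1-ol | OCCC/C(C)=C/I | intermediate
11 | (4E)-5-iodo-4-methylpent-4-enal | O=CCC/C(C)=C/I | intermediate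
12 | ethyl 2-[bis(2,2,2-trifluoroethoxy)phosphoryl]propanoate | CCOC(=O)C(C)P(=O)(OCC(F)(F)F)OCC(F)(F)F | starting material
13 | ethyl (2Z,6E)-7-iodo-2,6-dimethylhepta-2,6-dienoate | C/C(=C/CC/C(C)=C/I)C(=O)OCC | intermediate
14 | 9-{2-[(2R)-2,5-dimethyl-7-[(triisopropylsilyl)oxy]chroman-2-yl]ethyl}-9-borabicyclo[3.3.1]nonane | C1CCC2CCCC1B2CC[C@]1(C)CCc2c(C)cc(O[Si](C(C)C)(C(C)C)C(C)C)cc2O1 | intermediate
15 | ethyl (2Z,6E)-9-{(2R)-2,5-dimethyl-7-[(triisopropylsilyl)oxy]chroman-2-yl}-2,6-dimethylnona-2,6-dienoate | C/C(=C/CC/C(C)=C/CC[C@]1(C)CCc2c(C)cc(O[Si](C(C)C)(C(C)C)C(C)C)cc2O1)C(=O)OCC | intermediate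
16 | (2Z,6E)-9-[(2R)-7-hydroxy-2,5-dimethylchroman-2-yl]-2,6-dimethylnona-2,6-dienoic acid | C/C(=C/CC/C(C)=C/CC[C@]1(C)CCc2c(C)cc(O)cc2O1)C(=O)O | target

Total step count: 9. Longest linear sequence: 6 steps (1, 2, 3, 4, 8, 9); steps 5–7 build the iodide in parallel.

Steps most likely to fail

Step 4 may suffer from weak facial discrimination of the trisubstituted alkene in the oxypalladation, or from loss of turnover through precipitation of palladium and alkene isomerization. The fallback sets out from 3 and comes back at 7. But-2-yn-1-ol is treated with NaAlH2(OCH2CH2OCH3)2 and then I2 to give (Z)-3-iodobut-2-en-1-ol F1. Compound 3 is hydroborated with 9-BBN and coupled with F1 (PdCl2(dppf)·CH2Cl2, aq K3PO4) to give 2-[(3Z)-5-hydroxy-3-methylpent-3-en-1-yl]-3-methyl-5-[(triisopropylsilyl)oxy]phenol F2. Methyl chloroformate and pyridine at −20 °C should acylate the primary allylic alcohol ahead of the hindered phenol to give (2Z)-5-{2-hydroxy-6-methyl-4-[(triisopropylsilyl)oxy]phenyl}-3-methylpent-2-en-1-yl methyl carbonate F3. Palladium-catalysed asymmetric allylic alkylation (Pd2(dba)3·CHCl3, DACH-phenyl bis(diphenylphosphinobenzamide) ligand, AcOH, CH2Cl2) then closes the phenol onto the more substituted terminus of the π-allyl complex to give 7, the ligand enantiomer being chosen for the (S) product.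

Step 3 may suffer from consumption of borane by the free phenol, oligomerization of the electron-rich vinylphenol, and slow transmetalation with the hindered alkenyl bromide. The fallback sets out from 2, bypasses steps 2 and 3, and comes back at 6. Wittig reaction of 2 with Ph3P=CHCOCH3 (toluene, 80 °C) gives (3E)-4-{2-hydroxy-6-methyl-4-[(triisopropylsilyl)oxy]phenyl}but-3-en-2-one F4. Hydrogenation (H2, Pd/C, EtOAc) gives 4-{2-hydroxy-6-methyl-4-[(triisopropylsilyl)oxy]phenyl}butan-2-one F5. Wittig reaction of F5 with excess ethylidenetriphenylphosphorane (from Ph3PCH2CH3Br and KOtBu) should give 6 as the predominant (Z) isomer; the minor (E) isomer is expected to converge on the same chroman in step 4.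

Step 8 may suffer from slow transmetalation of the borane next to the quaternary carbon, with protodeboronation or reduction of the iodide taking over. The fallback sets out from 7 and comes back at 15. Hydroboration–oxidation (9-BBN, then NaBO3·4H2O) gives 2-{(2S)-2,5-dimethyl-7-[(triisopropylsilyl)oxy]chroman-2-yl}ethanol F6. I2, PPh3 and imidazole give (2S)-2-(2-iodoethyl)-2,5-dimethyl-7-[(triisopropylsilyl)oxy]chroman F7. Zinc insertion (Zn dust, LiCl, THF) gives {2-[(2S)-2,5-dimethyl-7-[(triisopropylsilyl)oxy]chroman-2-yl]ethyl}zinc iodide F8, and Negishi coupling with 13 (Pd(PPh3)4, THF, rt) forms the same C8–C7 bond to give 15.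

Further compounds
F1 | step 4 | (Z)-3-iodobut-2-en-1-ol | OC/C=C(/C)I
F2 | step 4 | 2-[(3Z)-5-hydroxy-3-methylpent-3-en-1-yl]-3-methyl-5-[(triisopropylsilyl)oxy]phenol | OC/C=C(/C)CCc1c(C)cc(O[Si](C(C)C)(C(C)C)C(C)C)cc1O
F3 | step 4 | (2Z)-5-{2-hydroxy-6-methyl-4-[(triisopropylsilyl)oxy]phenyl}-3-methylpent-2-en-1-yl methyl carbonate | COC(=O)OC/C=C(/C)CCc1c(C)cc(O[Si](C(C)C)(C(C)C)C(C)C)cc1O
F4 | step 3 | (3E)-4-{2-hydroxy-6-methyl-4-[(triisopropylsilyl)oxy]phenyl}but-3-en-2-one | CC(=O)/C=C/c1c(C)cc(O[Si](C(C)C)(C(C)C)C(C)C)cc1O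
F5 | step 3 | 4-{2-hydroxy-6-methyl-4-[(triisopropylsilyl)oxy]phenyl}butan-2-one | CC(=O)CCc1c(C)cc(O[Si](C(C)C)(C(C)C)C(C)C)cc1O
F6 | step 8 | 2-{(2S)-2,5-dimethyl-7-[(triisopropylsilyl)oxy]chroman-2-yl}ethanol | OCC[C@]1(C)CCc2c(C)cc(O[Si](C(C)C)(C(C)C)C(C)C)cc2O1
F7 | step 8 | (2S)-2-(2-iodoethyl)-2,5-dimethyl-7-[(triisopropylsilyl)oxy]chroman | ICC[C@]1(C)CCc2c(C)cc(O[Si](C(C)C)(C(C)C)C(C)C)cc2O1
F8 | step 8 | {2-[(2S)-2,5-dimethyl-7-[(triisopropylsilyl)oxy]chroman-2-yl]ethyl}zinc iodide | I[Zn]CC[C@]1(C)CCc2c(C)cc(O[Si](C(C)C)(C(C)C)C(C)C)cc2O1
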